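- Retrosynthesis: hydrolyse the two tropolone methyl ethers, open both pyrans at O1–C9a and O1′–C9a′, cut the two sp3–sp2 bonds C4–C4a and C4′–C4a′, then cut the central C–C bond of the diene.
- Enabling feature: each pyran has a short arm (C2–C3(Me)–C4 and C2′–C3′–C4′) between its carbinol carbon and the tropolone carbon C4a/C4a′. C4 and C4′ are therefore the terminal carbons of an isopropenyl carbinol and a vinyl carbinol at the two ends of one dienediol.
- Forward, chain: two enal alkynylations, each with its own silylacetylene, give an E-vinyl iodide and an E-vinylstannane; Stille union gives the tetraene bis-silyl ether 16.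
- Forward, tropone: 2-methylanisole is taken by Birch reduction, dibromocarbene addition, dihydroxylation and oxidative ring expansion to bromotropolone 22, then O-methylated to 23.
- Forward, union and rings: double hydroboration of 16 and double B-alkyl Suzuki coupling with 23 join the chain to both tropones without closing a ring. After desilylation both pyrans close together by alkoxide addition–elimination at C9a/C9a′, and hydrolysis frees the tropolones.
- Stereochemistry: C2 and C2′ come from ligand-controlled alkynylation, C3 from 1,2-induction in the hydroboration, and the E,E-diene from syn-hydrometalation and stereoretentive coupling.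

Key step: step 15

Assumption: the (R,R)-ProPhenol/ZnMe2 catalyst is taken to deliver the alkynyl group to the Si face of both enals, giving the (R)-carbinols 4 and 12; if the sense is the reverse, the (S,S)-ligand is used in steps 1 and 5 and nothing else changes.

**Route**

Step 1
Reactants: 1 methacrolein; 2 trimethylsilylacetylene
Product: 4 (R)-4-methyl-1-(trimethylsilyl)pent-4-en-1-yn-3-ol, via methyl[(trimethylsilyl)ethynyl]zinc 3 (not isolated)
Conditions: 2, ZnMe2, (R,R)-ProPhenol (10 mol%), Ph3P=O (20 mol%), toluene, rt; then 1 added slowly, 0–4 °C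
Reagents that add atoms: none
Why: Catalytic enantioselective 1,2-alkynylation of an α,β-unsaturated aldehyde by the zinc acetylide held in the dinuclear zinc–ProPhenol pocket, which should select one face of the aldehyde and so set the carbinol centre that becomes C2.

Step 2
Reactants: 4 (R)-4-methyl-1-(trimethylsilyl)pent-4-en-1-yn-3-ol
Product: 5 (R)-tert-butyldimethyl{[4-methyl-1-(trimethylsilyl)pent-4-en-1-yn-3-yl]oxy}silane
Conditions: TBSCl, imidazole, DMF, 0 °C → rt
Reagents that add atoms: tert-butyldimethylsilyl chloride, CC(C)(C)[Si](C)(C)Cl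
Why: Standard O-silylation of a secondary alcohol, which also makes the small carbinol less volatile and later directs the hydroboration.

Step 3
Reactants: 5 (R)-tert-butyldimethyl{[4-methyl-1-(trimethylsilyl)pent-4-en-1-yn-3-yl]oxy}silane
Product: 6 (R)-tert-butyldimethyl[(4-methylpent-4-en-1-yn-3-yl)oxy]silane
Conditions: K2CO3, MeOH, 0 °C → rt
Reagents that add atoms: none
Why: Methanolysis cleaves the C(sp)–Si bond selectively, while the hindered O–Si bond of the TBS ether should be untouched.

Step 4
Reactants: 6 (R)-tert-butyldimethyl[(4-methylpent-4-en-1-yn-3-yl)oxy]silane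
Product: 8 (S,E)-tert-butyl[(1-iodo-4-methylpenta-1,4-dien-3-yl)oxy]dimethylsilane, via alkenylzirconocene chloride 7 (not isolated)
Conditions: Cp2Zr(H)Cl, THF, rt, dark; then I2, −78 → 0 °C
Reagents that add atoms: iodine, II
Why: Hydrozirconation adds Zr–H syn across the terminal alkyne with zirconium on the terminal carbon (the 1,1-disubstituted alkene is much slower), and iodinolysis with retention should give the E-vinyl iodide.

Step 5
Reactants: 9 acrolein; 10 ethynyldimethyl(phenyl)silane
Product: 12 (R)-5-[dimethyl(phenyl)silyl]pent-1-en-4-yn-3-ol, via methyl{[dimethyl(phenyl)silyl]ethynyl}zinc 11 (not isolated)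
Conditions: 10, ZnMe2, (R,R)-ProPhenol (10 mol%), Ph3P=O (20 mol%), toluene, rt; then 9 added slowly, 0–4 °C
Reagents that add atoms: none
Why: The same ProPhenol-catalysed zinc acetylide 1,2-addition, with the same facial sense, should set the carbinol centre that becomes C2′; the dimethylphenylsilyl alkyne is chosen for this smallest carbinol of the route because its adduct is non-volatile and UV-visible, and slow addition limits polymerisation of the enal.

Step 6
Reactants: 12 (R)-5-[dimethyl(phenyl)silyl]pent-1-en-4-yn-3-ol
Product: 13 (R)-tert-butyl({5-[dimethyl(phenyl)silyl]pent-1-en-4-yn-3-yl}oxy)dimethylsilane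
Conditions: TBSCl, imidazole, DMF, 0 °C → rt
Reagents that add atoms: tert-butyldimethylsilyl chloride, CC(C)(C)[Si](C)(C)Cl
Why: Standard O-silylation of the secondary allylic/propargylic alcohol under non-acidic conditions.

Step 7
Reactants: 13 (R)-tert-butyl({5-[dimethyl(phenyl)silyl]pent-1-en-4-yn-3-yl}oxy)dimethylsilane
Product: 14 (R)-tert-butyldimethyl(pent-1-en-4-yn-3-yloxy)silane
Conditions: K2CO3, MeOH, 0 °C → rt
Reagents that add atoms: none
Why: Selective protodesilylation of the alkynylsilane by methoxide, which attacks the aryl-bearing silicon on sp-carbon at least as readily as a trimethylsilyl group, with the TBS ether retained.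

Step 8
Reactants: 14 (R)-tert-butyldimethyl(pent-1-en-4-yn-3-yloxy)silane
Product: 15 (R,E)-tert-butyldimethyl{[1-(tributylstannyl)penta-1,4-dien-3-yl]oxy}silane
Conditions: Bu3SnH, Pd(PPh3)2Cl2 (3 mol%), THF, 0 °C
Reagents that add atoms: tributyltin hydride, CCCC[SnH](CCCC)CCCC
Why: Palladium-catalysed hydrostannylation is specific for the alkyne and adds Sn–H syn, and the bulky propargylic silyloxy group should steer tin to the distal carbon to give mainly the E-β-stannane (a minor internal isomer would be removed by chromatography).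

Step 9
Reactants: 8 (S,E)-tert-butyl[(1-iodo-4-methylpenta-1,4-dien-3-yl)oxy]dimethylsilane; 15 (R,E)-tert-butyldimethyl{[1-(tributylstannyl)penta-1,4-dien-3-yl]oxy}silane
Product: 16 (3S,4E,6E,8R)-3,8-bis(tert-butyldimethylsilyloxy)-2-methyldeca-1,4,6,9-tetraene
Conditions: Pd(MeCN)2Cl2 (5 mol%), DMF, rt, dark
Reagents that add atoms: none
Why: Stille coupling of a vinyl iodide with a vinylstannane proceeds with retention at both partners under neutral conditions, so the E,E-diene and both silyloxy stereocentres should be carried over unchanged.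

Step 10
Reactants: 17 2-methylanisole
Product: 18 1-methoxy-2-methylcyclohexa-1,4-diene
Conditions: Li, NH3 (l), THF, t-BuOH, −78 → −33 °C
Reagents that add atoms: none
Why: Birch reduction leaves both donor substituents on a surviving double bond, so the tetrasubstituted enol ether and an isolated disubstituted alkene result.

Step 11
Reactants: 18 1-methoxy-2-methylcyclohexa-1,4-diene
Product: 19 7,7-dibromo-1-methoxy-6-methylbicyclo[4.1.0]hept-3-ene (racemic)
Conditions: CHBr3, KOtBu, pentane, −20 → 0 °C
Reagents that add atoms: bromoform, BrC(Br)Br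
Why: Electrophilic dibromocarbene adds to the most electron-rich, tetrasubstituted enol ether double bond in preference to the disubstituted alkene (cheletropic cyclopropanation); the labile adduct is kept cold and used at once.

Step 12
Reactants: 19 7,7-dibromo-1-methoxy-6-methylbicyclo[4.1.0]hept-3-ene
Product: 20 7,7-dibromo-1-methoxy-6-methylbicyclo[4.1.0]heptane-3,4-diol (racemic cis-diol)
Conditions: OsO4 (2 mol%), NMO, acetone/H2O, 0 °C → rt
Reagents that add atoms: N-methylmorpholine N-oxide, C[N+]1([O-])CCOCC1; water, O
Why: Catalytic syn-dihydroxylation of the remaining alkene under slightly basic conditions, expected on the face away from the dibromomethylene bridge; the configuration is immaterial because every stereocentre is erased in step 13.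

Step 13
Reactants: 20 7,7-dibromo-1-methoxy-6-methylbicyclo[4.1.0]heptane-3,4-diol
Product: 22 5-bromo-2-hydroxy-4-methoxy-6-methylcyclohepta-2,4,6-trien-1-one, via bicyclic 1,2-dione 21 (not isolated)
Conditions: TFAA, DMSO, CH2Cl2, −60 °C; then Et3N, −60 °C → rt
Reagents that add atoms: none
Why: Swern-type oxidation gives the 1,2-dione, whose amine-promoted enolisation opens the methoxy-substituted dibromocyclopropane with loss of bromide; tautomerisation then gives the tropolone with the carbene carbon as C5–Br between the methoxy- and methyl-bearing carbons.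

Step 14
Reactants: 22 5-bromo-2-hydroxy-4-methoxy-6-methylcyclohepta-2,4,6-trien-1-one
Product: 23 5-bromo-2,4-dimethoxy-6-methylcyclohepta-2,4,6-trien-1-one
Conditions: MeI, K2CO3, DMF, rt; chromatographic separation
Reagents that add atoms: iodomethane, CI
Why: O-alkylation of the tropolonate; the ether with the methyl on the other tropolone oxygen is an expected co-product, is removed by chromatography and can be hydrolysed back to 22.

Step 15
Reactants: 16 (3S,4E,6E,8R)-3,8-bis(tert-butyldimethylsilyloxy)-2-methyldeca-1,4,6,9-tetraene; 23 5-bromo-2,4-dimethoxy-6-methylcyclohepta-2,4,6-trien-1-one (2.3 equiv)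
Product: 25 5,5′-[(2R,3R,4E,6E,8R)-3,8-bis(tert-butyldimethylsilyloxy)-2-methyldeca-4,6-diene-1,10-diyl]bis(2,4-dimethoxy-6-methylcyclohepta-2,4,6-trien-1-one), via bis(9-BBN) alkylborane 24 (not isolated)
Conditions: 9-BBN (2.4 equiv), THF, 0 °C → rt; then 23, Pd(OAc)2 (10 mol%), SPhos (20 mol%), K3PO4 (aq), THF, 50 °C
Reagents that add atoms: none
Why: The B–H bond of 9-BBN adds syn through a four-centre transition state with boron on the terminal carbon of the isopropenyl and vinyl groups, and the two primary alkylboranes are coupled in the same flask: zerovalent palladium inserts into the C5–Br bond of 23, the base-activated borate transfers its primary alkyl group, and reductive elimination forms C4–C4a and C4′–C4a′ (B-alkyl Suzuki–Miyaura coupling of a hydroborated terminal alkene with an sp2 halide is the closest known type). No ring is closed in this step. The one new stereocentre, C3, is set by 1,2-induction from the silyloxy-bearing C2: the 1,1-disubstituted alkene reacts with the carbinol hydrogen near the alkene plane and the bulky dialkylborane approaches the face away from the dienyl chain, the known anti preference of 9-BBN with α-oxygenated 1,1-disubstituted alkenes, which gives the 2,3-anti and later trans arrangement. The step needs site selectivity for the two terminal alkenes over the internal E,E-diene, which the steric demand of 9-BBN and the flanking silyloxy groups should secure, and it needs coupling at a bromide flanked by methoxy and methyl, for which the bulky electron-rich SPhos ligand is chosen so that transmetalation and reductive elimination outrun β-hydride elimination. Bromide rather than iodide is used because the ring expansion delivers it directly and the electron-poor tropone C–Br bond adds readily; the methyl ethers, silyl ethers and diene should be inert.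

Step 16
Reactants: 25 bis(tropone) bis-silyl ether
Product: 26 5,5′-[(2R,3R,4E,6E,8R)-3,8-dihydroxy-2-methyldeca-4,6-diene-1,10-diyl]bis(2,4-dimethoxy-6-methylcyclohepta-2,4,6-trien-1-one)
Conditions: TBAF, AcOH (1:1), THF, 0 °C → rt
Reagents that add atoms: none
Why: Fluoride cleaves both secondary TBS ethers, and buffering with acetic acid keeps the medium near neutral so that the diol is isolated before any base-driven chemistry at the tropones.

Step 17
Reactants: 26 bis(tropone) diol
Product: 27 (2R,3R)-8-methoxy-2-{(1E,3E)-4-[(2R)-8-methoxy-5-methyl-7-oxo-2,3,4,7-tetrahydrocyclohepta[b]pyran-2-yl]buta-1,3-dien-1-yl}-3,5-dimethyl-3,4-dihydrocyclohepta[b]pyran-7(2H)-one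
Conditions: KOtBu (0.3 equiv), 4 Å molecular sieves, THF, 0 °C → rt
Reagents that add atoms: none
Why: Base-catalysed intramolecular addition–elimination (nucleophilic vinylic substitution, 6-endo-trig): each alkoxide adds to the methoxy-bearing C4 of its tropone (future C9a), the δ-carbon of the dienone, and the released methoxide carries the chain; both pyrans close with the carbinol C–O bonds untouched, so C2, C3 and C2′ are retained.

Step 18
Reactants: 27 bis-pyran bis(methyl ether)
Product: 28 (2R,3R)-8-hydroxy-2-{(1E,3E)-4-[(2R)-8-hydroxy-5-methyl-7-oxo-2,3,4,7-tetrahydrocyclohepta[b]pyran-2-yl]buta-1,3-dien-1-yl}-3,5-dimethyl-3,4-dihydrocyclohepta[b]pyran-7(2H)-one (target)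
Conditions: LiOH (aq), THF/H2O, 40 °C; then AcOH to pH 5
Reagents that add atoms: lithium hydroxide, [Li+].[OH-]
Why: A 2-methoxytropone is a vinylogous ester and is hydrolysed by hydroxide addition–elimination at C8/C8′, the ring carbon next to the carbonyl and the most electrophilic one, while the ring-ether carbons C9a/C9a′ and the base-stable dienyl ethers should survive; the weakly acidic work-up avoids ionising the dienylic C2–O bonds.

**Compound list**

1 | methacrolein | CC(=C)C=O | starting material
2 | trimethylsilylacetylene | C#C[Si](C)(C)C | starting material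
3 | methyl[(trimethylsilyl)ethynyl]zinc | C[Zn]C#C[Si](C)(C)C | intermediate (not isolated)
4 | (R)-4-methyl-1-(trimethylsilyl)pent-4-en-1-yn-3-ol | C=C(C)[C@@H](O)C#C[Si](C)(C)C | intermediate
5 | (R)-tert-butyldimethyl{[4-methyl-1-(trimethylsilyl)pent-4-en-1-yn-3-yl]oxy}silane | C=C(C)[C@@H](O[Si](C)(C)C(C)(C)C)C#C[Si](C)(C)C | intermediate
6 | (R)-tert-butyldimethyl[(4-methylpent-4-en-1-yn-3-yl)oxy]silane | C=C(C)[C@@H](O[Si](C)(C)C(C)(C)C)C#C | intermediate
7 | (E)-alkenylzirconocene chloride from 6 | C=C(C)[C@@H](O[Si](C)(C)C(C)(C)C)/C=C/[Zr](Cl)(C1C=CC=C1)C1C=CC=C1 | intermediate (not isolated)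
8 | (S,E)-tert-butyl[(1-iodo-4-methylpenta-1,4-dien-3-yl)oxy]dimethylsilane | C=C(C)[C@@H](O[Si](C)(C)C(C)(C)C)/C=C/I | intermediate
9 | acrolein | C=CC=O | starting material
10 | ethynyldimethyl(phenyl)silane | C#C[Si](C)(C)c1ccccc1 | starting material
11 | methyl{[dimethyl(phenyl)silyl]ethynyl}zinc | C[Zn]C#C[Si](C)(C)c1ccccc1 | intermediate (not isolated)
12 | (R)-5-[dimethyl(phenyl)silyl]pent-1-en-4-yn-3-ol | C=C[C@@H](O)C#C[Si](C)(C)c1ccccc1 | intermediate
13 | (R)-tert-butyl({5-[dimethyl(phenyl)silyl]pent-1-en-4-yn-3-yl}oxy)dimethylsilane | C=C[C@@H](O[Si](C)(C)C(C)(C)C)C#C[Si](C)(C)c1ccccc1 | intermediate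
14 | (R)-tert-butyldimethyl(pent-1-en-4-yn-3-yloxy)silane | C=C[C@@H](O[Si](C)(C)C(C)(C)C)C#C | intermediate
15 | (R,E)-tert-butyldimethyl{[1-(tributylstannyl)penta-1,4-dien-3-yl]oxy}silane | C=C[C@@H](O[Si](C)(C)C(C)(C)C)/C=C/[Sn](CCCC)(CCCC)CCCC | intermediate
16 | (3S,4E,6E,8R)-3,8-bis(tert-butyldimethylsilyloxy)-2-methyldeca-1,4,6,9-tetraene | C=C(C)[C@H](/C=C/C=C/[C@H](O[Si](C)(C)C(C)(C)C)C=C)O[Si](C)(C)C(C)(C)C | intermediate
17 | 2-methylanisole | COc1ccccc1C | starting material
18 | 1-methoxy-2-methylcyclohexa-1,4-diene | COC1=C(C)CC=CC1 | intermediate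
19 | 7,7-dibromo-1-methoxy-6-methylbicyclo[4.1.0]hept-3-ene (racemic, cis-fused; one enantiomer drawn) | CO[C@]12CC=CC[C@@]1(C)C2(Br)Br | intermediate
20 | 7,7-dibromo-1-methoxy-6-methylbicyclo[4.1.0]heptane-3,4-diol (racemic; cis-diol drawn anti to the CBr2 bridge; one enantiomer drawn) | CO[C@]12C[C@H](O)[C@H](O)C[C@@]1(C)C2(Br)Br | intermediate
21 | 7,7-dibromo-1-methoxy-6-methylbicyclo[4.1.0]heptane-3,4-dione (racemic; one enantiomer drawn) | CO[C@]12CC(=O)C(=O)C[C@@]1(C)C2(Br)Br | intermediate (not isolated)
22 | 5-bromo-2-hydroxy-4-methoxy-6-methylcyclohepta-2,4,6-trien-1-one | Cc1cc(=O)c(O)cc(OC)c1Br | intermediate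
23 | 5-bromo-2,4-dimethoxy-6-methylcyclohepta-2,4,6-trien-1-one | Cc1cc(=O)c(OC)cc(OC)c1Br | intermediate
24 | bis(9-BBN) alkylborane from 16 (boron on C1 and C10; 2R,3R,8R) | C1CC2CCCC(C1)B2C[C@@H](C)[C@H](/C=C/C=C/[C@@H](CCB1C2CCCC1CCC2)O[Si](C)(C)C(C)(C)C)O[Si](C)(C)C(C)(C)C | intermediate (not isolated)
25 | 5,5′-[(2R,3R,4E,6E,8R)-3,8-bis(tert-butyldimethylsilyloxy)-2-methyldeca-4,6-diene-1,10-diyl]bis(2,4-dimethoxy-6-methylcyclohepta-2,4,6-trien-1-one) | Cc1cc(=O)c(OC)cc(OC)c1C[C@@H](C)[C@H](/C=C/C=C/[C@@H](CCc1c(C)cc(=O)c(OC)cc1OC)O[Si](C)(C)C(C)(C)C)O[Si](C)(C)C(C)(C)C | intermediate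
26 | 5,5′-[(2R,3R,4E,6E,8R)-3,8-dihydroxy-2-methyldeca-4,6-diene-1,10-diyl]bis(2,4-dimethoxy-6-methylcyclohepta-2,4,6-trien-1-one) | Cc1cc(=O)c(OC)cc(OC)c1C[C@@H](C)[C@H](/C=C/C=C/[C@@H](CCc1c(C)cc(=O)c(OC)cc1OC)O)O | intermediate
27 | bis(8-O-methyl) ether of the target | Cc1cc(=O)c(OC)cc2c1C[C@@H](C)[C@H](/C=C/C=C/[C@H]1CCc3c(C)cc(=O)c(OC)cc3O1)O2 | intermediate
28 | (2R,3R)-8-hydroxy-2-{(1E,3E)-4-[(2R)-8-hydroxy-5-methyl-7-oxo-2,3,4,7-tetrahydrocyclohepta[b]pyran-2-yl]buta-1,3-dien-1-yl}-3,5-dimethyl-3,4-dihydrocyclohepta[b]pyran-7(2H)-one | Cc1cc(=O)c(O)cc2c1C[C@@H](C)[C@H](/C=C/C=C/[C@H]1CCc3c(C)cc(=O)c(O)cc3O1)O2 | target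

**Count and risks**

Total: 18 steps. Longest linear sequence: 9 steps (steps 1–4, 9, 15–18; the acrolein branch, steps 5–9 and 15–18, and the tropone branch, steps 10–14 and 15–18, are equally long).

Step 15. The hydroboration may discriminate poorly between the two faces of the isopropenyl group, because the dienyl substituent is slimmer than the alkyl groups for which the anti preference is established. Transfer of the β-branched alkyl group to the crowded tropone–palladium intermediate may also be slower than protodeboronation. The fallback separates the two events and changes the metal. From 16, hydroboration (9-BBN or dicyclohexylborane) with NaBO3 work-up would give the 1,10-diol F1, at which stage a C2 epimer can be removed by chromatography. Appel-type iodination (I2, PPh3, imidazole) would give the 1,10-diiodide F2, and zinc insertion (zinc dust, LiCl, THF) the bis(alkylzinc iodide) F3. A double Negishi coupling of F3 with 23 (Pd(OAc)2, SPhos, THF) comes back to the route at 25.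

Step 17. Addition of the alkoxide to the donor-substituted C4 of the tropone may be too slow, so that only one ring closes or base-induced degradation (enolisation through the ring methyl group, ring contraction of the methoxytropone) takes over. The fallback changes the electrophile from a 1,6-acceptor to a β-methoxy enone. From 22, the O-methylation of step 14 also provides the regioisomeric ether 5-bromo-2,6-dimethoxy-4-methylcyclohepta-2,4,6-trien-1-one F4, whose carbonyl sits next to the ring CH between the two oxygenated carbons. Double coupling of F4 with borane 24 as in step 15 would give the bis-silyl ether F5, and desilylation the diol F6. Alkoxide-catalysed closure, now a 1,4-addition–elimination at the β-carbon, would give the isomeric bis-pyran F7. Hydrolysis of F7 as in step 18 gives the same tropolone and comes back to the route at 28.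

Step 18. Hydroxide may also attack the ring-ether carbons C9a/C9a′ and open the pyrans, or the freed tropolones may not tolerate prolonged base. The fallback uses a tropolone protecting group that is removed by fluoride, not by attack on the ring. From 22, SEMCl and i-Pr2NEt in CH2Cl2 would give the 2-(trimethylsilyl)ethoxymethyl ether F8. Coupling of F8 with 24 as in step 15 would give the bis-silyl ether F9; HF·pyridine removes only the TBS groups to give the diol F10, and closure as in step 17 gives the bis-pyran F11. TBAF in DMPU at 45 °C then cleaves both acetal ethers and comes back to the route at 28.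

**Further compounds**

F1 | step 15 | 1,10-diol from double hydroboration–oxidation of 16 (configuration as in 25) | OC[C@@H](C)[C@H](/C=C/C=C/[C@@H](CCO)O[Si](C)(C)C(C)(C)C)O[Si](C)(C)C(C)(C)C
F2 | step 15 | 1,10-diiodide corresponding to F1 | IC[C@@H](C)[C@H](/C=C/C=C/[C@@H](CCI)O[Si](C)(C)C(C)(C)C)O[Si](C)(C)C(C)(C)C
F3 | step 15 | bis(alkylzinc iodide) from F2 | I[Zn]C[C@@H](C)[C@H](/C=C/C=C/[C@@H](CC[Zn]I)O[Si](C)(C)C(C)(C)C)O[Si](C)(C)C(C)(C)C
F4 | step 17 | 5-bromo-2,6-dimethoxy-4-methylcyclohepta-2,4,6-trien-1-one | Cc1cc(OC)c(=O)cc(OC)c1Br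
F5 | step 17 | regioisomeric bis(tropone) bis-silyl ether | Cc1cc(OC)c(=O)cc(OC)c1C[C@@H](C)[C@H](/C=C/C=C/[C@@H](CCc1c(C)cc(OC)c(=O)cc1OC)O[Si](C)(C)C(C)(C)C)O[Si](C)(C)C(C)(C)C
F6 | step 17 | regioisomeric bis(tropone) diol | Cc1cc(OC)c(=O)cc(OC)c1C[C@@H](C)[C@H](/C=C/C=C/[C@@H](CCc1c(C)cc(OC)c(=O)cc1OC)O)O
F7 | step 17 | regioisomeric bis-pyran bis(methyl ether) (carbonyl at C8, methoxy at C7) | Cc1cc(OC)c(=O)cc2c1C[C@@H](C)[C@H](/C=C/C=C/[C@H]1CCc3c(C)cc(OC)c(=O)cc3O1)O2
F8 | step 18 | 5-bromo-4-methoxy-6-methyl-2-{[2-(trimethylsilyl)ethoxy]methoxy}cyclohepta-2,4,6-trien-1-one | Cc1cc(=O)c(OCOCC[Si](C)(C)C)cc(OC)c1Br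
F9 | step 18 | SEM-protected bis(tropone) bis-silyl ether | Cc1cc(=O)c(OCOCC[Si](C)(C)C)cc(OC)c1C[C@@H](C)[C@H](/C=C/C=C/[C@@H](CCc1c(C)cc(=O)c(OCOCC[Si](C)(C)C)cc1OC)O[Si](C)(C)C(C)(C)C)O[Si](C)(C)C(C)(C)C
F10 | step 18 | SEM-protected bis(tropone) diol | Cc1cc(=O)c(OCOCC[Si](C)(C)C)cc(OC)c1C[C@@H](C)[C@H](/C=C/C=C/[C@@H](CCc1c(C)cc(=O)c(OCOCC[Si](C)(C)C)cc1OC)O)O
F11 | step 18 | SEM-protected bis-pyran | Cc1cc(=O)c(OCOCC[Si](C)(C)C)cc2c1C[C@@H](C)[C@H](/C=C/C=C/[C@H]1CCc3c(C)cc(=O)c(OCOCC[Si](C)(C)C)cc3O1)O2
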